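The numbers in the tables were computed for substances that don't exist, and the scatter is random.

At early times, in closed isothermal flasks where the complex Z trades a ligand for the incoming J and gives E, less E appears than Z goes: north-west at 2.00 min shows 5.3 % as E, less than the 9.00 % of its Z that has gone.

| setting | north-west | south-east | ash | oak |
|---|---|---|---|---|
| Z | 2 M | 2 M | 2.0 M | 2.0 M |
| J | 0.55 equiv | 0.81 equiv | 0.800 equiv | 1.20 equiv |
| remark | run made earlier | run made earlier |  |  |
| time |  |  | 25 min | 25 min |

| run | time / min | Z / % | E / % |
|---|---|---|---|
| north-west | 2.00 | 91.0 | 5.3 |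
| north-west | 5.00 | 80.6 | 11.4 |
| north-west | 10.0 | 68.4 | 19.2 |
| north-west | 25.0 | 53.8 | 28.9 |
| south-east | 3.00 | 81.4 | 10.9 |
| south-east | 8.00 | 62.9 | 22.6 |
| south-east | 15.0 | 51.1 | 31.5 |
| south-east | 25.0 | 44.4 | 34.2 |

(each reading ± 0.5 percentage points)

- what has gone from Z into another species counts as reacted, even if it can come back

- part of the Z that has reacted at the end, ash
- part of the Z that has reacted at the end, oak
- what raising the equivalents of J from its lowest to its highest value here does to the part of the Z that has reacted (changes below 5 percentage points count as none) (it rises / it falls / no change)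

Dividing the rate at which Z vanishes into something unseen by the rate at which E appears removes time. What remains is the side share, (charged c(Z) − c(Z) − c(E))/c(E), a ratio of amounts at the moment of reading, which south-east reads at 25.0 min as 0.626. At 3.00 min the same run reads 0.706, a looser figure with c(E) still small, so the unseen part shows no lag behind E and forms the top rung of the ladder. On the next rung, south-east loses Z at 0.0620 min⁻¹ of its charge, a time scale of 16.1 min. Between 15.0 min and 25.0 min the pace has dropped to 0.00670 min⁻¹, a time scale of 149 min, longer than the 25 min asked. South-east therefore ends on the slow rung, with its reacted part equal to one plus the side share, times c(E).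

Ash, at 0.800 equiv, nearly repeats south-east, and with that run's E this reckoning gives 55.6 %. The forecast says 55.3 % (54 % to 56.7 %) for ash, slightly lower, and 66 % (61 % to 71 %) for oak, with the trend it rises: “Ash is almost the south-east run, so interpolating at 25 min gives about 55%.”

The flasks give 56.0 % for ash and 65.2 % for oak, and the trend is it rises, by 9.2 percentage points.

    Z + J ⇌ Q + E (K = 0.400, k = 0.0270 M⁻¹ min⁻¹)
    E + J ⇌ Q + D (K = 2.30, k = 0.00200 M⁻¹ min⁻¹)
    D + J ⇌ Q + G (K = 73.0, k = 0.0350 M⁻¹ min⁻¹)
    Q + Z ⇌ L, settled at all times (K = 1.40 M⁻¹)

Oak's final E of 40.0 % with the side share gives 65.0 %, and the unseen part there is L at 22.7 %, made from Z and the Q that the formation of E releases, beside D at 1.49 % and G at 1.05 %. The difference in equivalents of J may be called the main reason for the gap between oak and ash: with the J of ash, oak stands at 56.0 % instead of 65.2 %. In a neighbour of ash charged with 1.40 equiv of J, E at 41.6 % and the side share give 67.6 %; the computed result is 68.2 %.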